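**Retrosynthetic overview**

1. Last disconnection: both carbocycles (rings A and B) are made together in the final step by a catalyst-controlled, proton-initiated bicyclisation of the acyclic (3Z,7E,11E)-tetraene hydroxy-lactone. The cascade ends by proton loss to the tetrasubstituted ring alkene, and this step alone sets the two decalin stereocentres.
2. The acyclic hydroxy-lactone comes from an Evans syn-aldol (sets both side-chain stereocentres) between a (Z)-β,γ-unsaturated aldehyde and a succinate imide, followed by auxiliary reduction and lactonisation.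
3. The aldehyde comes from a Z-selective Wittig reaction of an α-silyloxy ketone with a C3 hydroxy-ylide; the ketone comes from C-alkylation of silyloxyacetone with (E,E)-farnesyl bromide.
4. Ring order: butyrolactone first (step 8), then rings A and B in one operation (step 9).

Assumption: the confined chiral IDPi Brønsted acid of step 9 is a catalyst prepared separately and is neither numbered nor counted; all numbered starting materials are catalogue chemicals.

**Route**

Step 1
Reactants: 1 (2E,6E)-farnesyl bromide; 2 1-[(tert-butyldimethylsilyl)oxy]propan-2-one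
Product: 4 (5E,9E)-1-[(tert-butyldimethylsilyl)oxy]-6,10,14-trimethylpentadeca-5,9,13-trien-2-one, via lithium enolate 3 (not isolated)
Conditions: 2 (1.5 equiv), LDA, THF, −78 °C; then 1, DMPU, −78 → −20 °C
Reagents that add atoms: none
Why: Kinetic deprotonation by LDA takes the unhindered methyl protons rather than the CH2 next to the bulky silyloxy group, and the lithium enolate is C-alkylated by the primary allylic bromide (enolate alkylation, SN2) with both E-alkenes retained; no stereocentre is formed.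

Step 2
Reactants: 4 (5E,9E)-1-[(tert-butyldimethylsilyl)oxy]-6,10,14-trimethylpentadeca-5,9,13-trien-2-one; 5 (3-hydroxypropyl)triphenylphosphonium bromide
Product: 7 (3Z,7E,11E)-4-{[(tert-butyldimethylsilyl)oxy]methyl}-8,12,16-trimethylheptadeca-3,7,11,15-tetraen-1-ol, via oxido ylide 6 (not isolated)
Conditions: 5, KHMDS (2 equiv), THF, 0 °C; then 4, −78 °C → rt; H2O work-up
Reagents that add atoms: none
Why: Wittig olefination of an α-alkoxy ketone (Still's Z-selective variant): the lithium-free, non-stabilised ylide adds under kinetic control so that its chain ends up cis to the CH2OSi group, giving the (Z)-trisubstituted alkene.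

Step 3
Reactants: 7 (3Z,7E,11E)-4-{[(tert-butyldimethylsilyl)oxy]methyl}-8,12,16-trimethylheptadeca-3,7,11,15-tetraen-1-ol
Product: 8 (3Z,7E,11E)-4-{[(tert-butyldimethylsilyl)oxy]methyl}-8,12,16-trimethylheptadeca-3,7,11,15-tetraenal
Conditions: DMP, pyridine, CH2Cl2, 0 °C → rt; used crude at once
Reagents that add atoms: none
Why: Dess–Martin oxidation under pyridine buffering stops at the aldehyde and is mild enough that the β,γ-alkene does not move into conjugation.

Step 4
Reactants: 9 4-(tert-butoxy)-4-oxobutanoic acid; 10 (4S)-4-benzyl-1,3-oxazolidin-2-one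
Product: 12 tert-butyl 4-[(4S)-4-benzyl-2-oxo-1,3-oxazolidin-3-yl]-4-oxobutanoate, via mixed pivalic anhydride 11 (not isolated)
Conditions: 9, PivCl, Et3N, THF, −20 °C; then 10, LiCl, rt
Reagents that add atoms: none
Why: N-acylation of the oxazolidinone through the mixed anhydride, which is attacked at the less hindered succinyl carbonyl; the auxiliary stereocentre is untouched.

Step 5
Reactants: 12 tert-butyl 4-[(4S)-4-benzyl-2-oxo-1,3-oxazolidin-3-yl]-4-oxobutanoate; 8 (3Z,7E,11E)-4-{[(tert-butyldimethylsilyl)oxy]methyl}-8,12,16-trimethylheptadeca-3,7,11,15-tetraenal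
Product: 14 tert-butyl (3S,4R,6Z,10E,14E)-3-{[(4S)-4-benzyl-2-oxo-1,3-oxazolidin-3-yl]carbonyl}-7-{[(tert-butyldimethylsilyl)oxy]methyl}-4-hydroxy-11,15,19-trimethylicosa-6,10,14,18-tetraenoate, via (Z)-boron enolate 13 (not isolated)
Conditions: 12, Bu2BOTf (1.1 equiv), iPr2NEt (1.05 equiv), CH2Cl2, 0 °C; then 8, −78 → 0 °C; pH 7 buffer, MeOH, H2O2
Reagents that add atoms: none
Why: Evans syn-aldol reaction: the (Z)-dibutylboron enolate reacts through a Zimmerman–Traxler chair in which the (S)-benzyl auxiliary shields one enolate face, setting both new centres as the (3S,4R) syn adduct, which has the spatial arrangement of the carbinol carbon (R) and lactone C4 (R) of the target; the aldehyde meets no free amine at −78 °C, so its alkene stays in place.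

Step 6
Reactants: 14 tert-butyl (3S,4R,6Z,10E,14E)-3-{[(4S)-4-benzyl-2-oxo-1,3-oxazolidin-3-yl]carbonyl}-7-{[(tert-butyldimethylsilyl)oxy]methyl}-4-hydroxy-11,15,19-trimethylicosa-6,10,14,18-tetraenoate
Product: 15 tert-butyl (3S,4R,6Z,10E,14E)-3-{[(4S)-4-benzyl-2-oxo-1,3-oxazolidin-3-yl]carbonyl}-4-[(tert-butyldimethylsilyl)oxy]-7-{[(tert-butyldimethylsilyl)oxy]methyl}-11,15,19-trimethylicosa-6,10,14,18-tetraenoate
Conditions: TBSOTf (1.2 equiv), 2,6-lutidine, CH2Cl2, −78 → 0 °C
Reagents that add atoms: tert-butyldimethylsilyl trifluoromethanesulfonate, CC(C)(C)[Si](C)(C)OS(=O)(=O)C(F)(F)F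
Why: O-silylation of the secondary alcohol with a silyl triflate and a hindered pyridine base blocks this oxygen so that only the primary hydroxyl can later close the lactone; no stereocentre is touched.

Step 7
Reactants: 15 tert-butyl (3S,4R,6Z,10E,14E)-3-{[(4S)-4-benzyl-2-oxo-1,3-oxazolidin-3-yl]carbonyl}-4-[(tert-butyldimethylsilyl)oxy]-7-{[(tert-butyldimethylsilyl)oxy]methyl}-11,15,19-trimethylicosa-6,10,14,18-tetraenoate
Product: 16 tert-butyl (3R,4R,6Z,10E,14E)-4-[(tert-butyldimethylsilyl)oxy]-7-{[(tert-butyldimethylsilyl)oxy]methyl}-3-(hydroxymethyl)-11,15,19-trimethylicosa-6,10,14,18-tetraenoate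
Conditions: LiBH4, H2O (1 equiv), Et2O, 0 °C
Reagents that add atoms: none
Why: Reductive cleavage of the N-acyl oxazolidinone: hydride attacks the activated exocyclic imide carbonyl while the tert-butyl ester and silyl ethers are inert at 0 °C, giving the primary alcohol without epimerising the adjacent centre (the descriptor changes from S to R only through CIP priorities).

Step 8
Reactants: 16 tert-butyl (3R,4R,6Z,10E,14E)-4-[(tert-butyldimethylsilyl)oxy]-7-{[(tert-butyldimethylsilyl)oxy]methyl}-3-(hydroxymethyl)-11,15,19-trimethylicosa-6,10,14,18-tetraenoate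
Product: 18 (4R)-4-[(1R,3Z,7E,11E)-1-hydroxy-4-(hydroxymethyl)-8,12,16-trimethylheptadeca-3,7,11,15-tetraen-1-yl]oxolan-2-one, via bis-silyl lactone 17 (not isolated)
Conditions: TsOH·H2O (5 mol %), CH2Cl2, rt; then 48% aq. HF, MeCN, 0 °C → rt
Reagents that add atoms: none
Why: Acid-catalysed intramolecular transesterification (5-exo lactonisation of a γ-hydroxy tert-butyl ester) closes the butyrolactone on the only free hydroxyl, and HF then cleaves both Si–O bonds without opening or shifting the lactone; catalytic sulfonic acid at rt and aqueous HF leave the trisubstituted alkenes alone.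

Step 9
Reactants: 18 (4R)-4-[(1R,3Z,7E,11E)-1-hydroxy-4-(hydroxymethyl)-8,12,16-trimethylheptadeca-3,7,11,15-tetraen-1-yl]oxolan-2-one
Product: 19 (4R)-4-[(1R,3Z)-1-hydroxy-4-(hydroxymethyl)-6-[(4aS,8aS)-2,5,5,8a-tetramethyl-3,4,4a,5,6,7,8,8a-octahydronaphthalen-1-yl]hex-3-en-1-yl]oxolan-2-one (target)
Conditions: chiral IDPi Brønsted acid (5 mol %, enantiomer giving the 4aS,8aS series), (CF3)3COH–CH2Cl2, −40 °C; then 0 °C to equilibrate alkene isomers
Reagents that add atoms: none
Why: Proposed new method: the closest known reactions are the confined-IDPi/fluoroalcohol-catalysed asymmetric bicyclisation of homofarnesol to ambrox and chiral Lewis-acid-assisted Brønsted-acid polyene cyclisations; the chiral acid protonates one face of the terminal isopropylidene group, the two (E)-trisubstituted alkenes close through a chair–chair Stork–Eschenmoser array (two anti additions give the trans ring fusion, 4aS,8aS under catalyst control and independent of the remote side-chain centres), the fourth alkene stays out because attack through it would place the cation next to the hydroxymethyl oxygen, and the tertiary ring cation, with no nucleophile in reach, loses a proton, reversible re-protonation of the tri- and 1,1-disubstituted alkene isomers by the same acid funnelling material to the tetrasubstituted ring alkene, the thermodynamic sink.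

**Compound list**

1 | (2E,6E)-farnesyl bromide | CC(C)=CCC/C(C)=C/CC/C(C)=C/CBr | starting material
2 | 1-[(tert-butyldimethylsilyl)oxy]propan-2-one | CC(=O)CO[Si](C)(C)C(C)(C)C | starting material
3 | lithium 3-[(tert-butyldimethylsilyl)oxy]prop-1-en-2-olate (kinetic enolate of 2) | [Li+].[O-]C(=C)CO[Si](C)(C)C(C)(C)C | intermediate
4 | (5E,9E)-1-[(tert-butyldimethylsilyl)oxy]-6,10,14-trimethylpentadeca-5,9,13-trien-2-one | CC(C)=CCC/C(C)=C/CC/C(C)=C/CCC(=O)CO[Si](C)(C)C(C)(C)C | intermediate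
5 | (3-hydroxypropyl)triphenylphosphonium bromide | OCCC[P+](c1ccccc1)(c1ccccc1)c1ccccc1.[Br-] | starting material
6 | potassium 3-(triphenyl-λ5-phosphanylidene)propan-1-olate (oxido ylide) | [K+].[O-]CCC=P(c1ccccc1)(c1ccccc1)c1ccccc1 | intermediate
7 | (3Z,7E,11E)-4-{[(tert-butyldimethylsilyl)oxy]methyl}-8,12,16-trimethylheptadeca-3,7,11,15-tetraen-1-ol | CC(C)=CCC/C(C)=C/CC/C(C)=C/CC/C(=C/CCO)CO[Si](C)(C)C(C)(C)C | intermediate
8 | (3Z,7E,11E)-4-{[(tert-butyldimethylsilyl)oxy]methyl}-8,12,16-trimethylheptadeca-3,7,11,15-tetraenal | CC(C)=CCC/C(C)=C/CC/C(C)=C/CC/C(=C/CC=O)CO[Si](C)(C)C(C)(C)C | intermediate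
9 | 4-(tert-butoxy)-4-oxobutanoic acid (mono-tert-butyl succinate) | CC(C)(C)OC(=O)CCC(=O)O | starting material
10 | (4S)-4-benzyl-1,3-oxazolidin-2-one | O=C1OC[C@H](Cc2ccccc2)N1 | starting material
11 | 4-(tert-butoxy)-4-oxobutanoic pivalic anhydride | CC(C)(C)OC(=O)CCC(=O)OC(=O)C(C)(C)C | intermediate
12 | tert-butyl 4-[(4S)-4-benzyl-2-oxo-1,3-oxazolidin-3-yl]-4-oxobutanoate | CC(C)(C)OC(=O)CCC(=O)N1[C@@H](Cc2ccccc2)COC1=O | intermediate
13 | (Z)-O-dibutylboryl enolate of 12 | CCCCB(CCCC)O/C(=C\CC(=O)OC(C)(C)C)N1[C@@H](Cc2ccccc2)COC1=O | intermediate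
14 | tert-butyl (3S,4R,6Z,10E,14E)-3-{[(4S)-4-benzyl-2-oxo-1,3-oxazolidin-3-yl]carbonyl}-7-{[(tert-butyldimethylsilyl)oxy]methyl}-4-hydroxy-11,15,19-trimethylicosa-6,10,14,18-tetraenoate | CC(C)=CCC/C(C)=C/CC/C(C)=C/CC/C(=C/C[C@@H](O)[C@H](CC(=O)OC(C)(C)C)C(=O)N1[C@@H](Cc2ccccc2)COC1=O)CO[Si](C)(C)C(C)(C)C | intermediate
15 | tert-butyl (3S,4R,6Z,10E,14E)-3-{[(4S)-4-benzyl-2-oxo-1,3-oxazolidin-3-yl]carbonyl}-4-[(tert-butyldimethylsilyl)oxy]-7-{[(tert-butyldimethylsilyl)oxy]methyl}-11,15,19-trimethylicosa-6,10,14,18-tetraenoate | CC(C)=CCC/C(C)=C/CC/C(C)=C/CC/C(=C/C[C@@H](O[Si](C)(C)C(C)(C)C)[C@H](CC(=O)OC(C)(C)C)C(=O)N1[C@@H](Cc2ccccc2)COC1=O)CO[Si](C)(C)C(C)(C)C | intermediate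
16 | tert-butyl (3R,4R,6Z,10E,14E)-4-[(tert-butyldimethylsilyl)oxy]-7-{[(tert-butyldimethylsilyl)oxy]methyl}-3-(hydroxymethyl)-11,15,19-trimethylicosa-6,10,14,18-tetraenoate | CC(C)=CCC/C(C)=C/CC/C(C)=C/CC/C(=C/C[C@@H](O[Si](C)(C)C(C)(C)C)[C@H](CC(=O)OC(C)(C)C)CO)CO[Si](C)(C)C(C)(C)C | intermediate
17 | (4R)-4-[(1R,3Z,7E,11E)-1-[(tert-butyldimethylsilyl)oxy]-4-{[(tert-butyldimethylsilyl)oxy]methyl}-8,12,16-trimethylheptadeca-3,7,11,15-tetraen-1-yl]oxolan-2-one | CC(C)=CCC/C(C)=C/CC/C(C)=C/CC/C(=C/C[C@@H](O[Si](C)(C)C(C)(C)C)[C@H]1COC(=O)C1)CO[Si](C)(C)C(C)(C)C | intermediate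
18 | (4R)-4-[(1R,3Z,7E,11E)-1-hydroxy-4-(hydroxymethyl)-8,12,16-trimethylheptadeca-3,7,11,15-tetraen-1-yl]oxolan-2-one | CC(C)=CCC/C(C)=C/CC/C(C)=C/CC/C(=C/C[C@@H](O)[C@H]1COC(=O)C1)CO | intermediate
19 | (4R)-4-[(1R,3Z)-1-hydroxy-4-(hydroxymethyl)-6-[(4aS,8aS)-2,5,5,8a-tetramethyl-3,4,4a,5,6,7,8,8a-octahydronaphthalen-1-yl]hex-3-en-1-yl]oxolan-2-one | CC1=C(CC/C(=C/C[C@@H](O)[C@H]2COC(=O)C2)CO)[C@@]2(C)CCCC(C)(C)[C@@H]2CC1 | target

**Step count and weak points**

Total step count: 9. Longest linear sequence: 8 (steps 1, 2, 3, 5, 6, 7, 8, 9, starting from 1); step 4 is a one-step side branch.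

The three steps most likely to fail:

Step 9. The bicyclisation is run on the complete, unprotected molecule. The er may fall short, and the wrong decalin antipode would then be a diastereomer that is hard to separate. Proton loss may also give the trisubstituted or exocyclic ring alkene, which might not equilibrate cleanly, and the primary allylic alcohol could ionise in the acidic fluoroalcohol. The fallback moves ring formation to the front of the route; it sets out from 7 and comes back at 19. Alcohol 7 carries no lactone, is two steps from the starting materials, and can be cyclised with the same catalyst or with a stoichiometric chiral SnCl4–binaphthol Lewis-acid-assisted Brønsted acid to the bicyclic alcohol F1. At that stage alkene isomers can be removed on AgNO3–silica and the er measured and corrected by preparative chiral chromatography before the chiral side chain is invested. The tetrasubstituted ring alkene is inert to everything that follows, so the route's own chemistry is repeated on the bicyclic series: Dess–Martin oxidation gives the aldehyde F2, the Evans aldol with 12 gives the adduct F3, silylation gives the bis-silyl ether F4, LiBH4 gives the primary alcohol F5, and TsOH followed by aqueous HF gives, through the bis-silyl lactone F6, the target 19.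

Step 2. The oxido ylide is basic and the ketone is enolisable, so enolisation or an eroded Z:E ratio could result. The fallback sets out from 4 and comes back at 8, replacing steps 2 and 3. Ketone 4 is treated with the simple non-stabilised ylide from [2-(1,3-dioxolan-2-yl)ethyl]triphenylphosphonium bromide and KHMDS, the case closest to the Z-selective α-alkoxy-ketone precedent, to give the (Z)-dioxolane F7. The acetal is then opened under non-acidic conditions (TESOTf, 2,6-lutidine, CH2Cl2, 0 °C; then water), which releases aldehyde 8 directly and avoids both the hydroxy-ylide and the alcohol oxidation.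

Step 1. The enolate may form partly on the silyloxy side, or the product may be alkylated twice. The fallback sets out from 2 (with 1) and comes back at 4. Ketone 2 is condensed with 1,1-dimethylhydrazine to the N,N-dimethylhydrazone F8, whose aza-enolate (LDA, THF, −78 °C) forms at the methyl group, the less substituted α-carbon, and is mono-alkylated by 1 to the alkylated hydrazone F9. Mild hydrolysis (aqueous oxalic acid/Et2O) then returns ketone 4.

**Further compounds**

F1 | step 9 | (3Z)-4-{[(tert-butyldimethylsilyl)oxy]methyl}-6-[(4aS,8aS)-2,5,5,8a-tetramethyl-3,4,4a,5,6,7,8,8a-octahydronaphthalen-1-yl]hex-3-en-1-ol | CC1=C(CC/C(=C/CCO)CO[Si](C)(C)C(C)(C)C)[C@@]2(C)CCCC(C)(C)[C@@H]2CC1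
F2 | step 9 | (3Z)-4-{[(tert-butyldimethylsilyl)oxy]methyl}-6-[(4aS,8aS)-2,5,5,8a-tetramethyl-3,4,4a,5,6,7,8,8a-octahydronaphthalen-1-yl]hex-3-enal | CC1=C(CC/C(=C/CC=O)CO[Si](C)(C)C(C)(C)C)[C@@]2(C)CCCC(C)(C)[C@@H]2CC1
F3 | step 9 | tert-butyl (3S,4R,6Z)-3-{[(4S)-4-benzyl-2-oxo-1,3-oxazolidin-3-yl]carbonyl}-7-{[(tert-butyldimethylsilyl)oxy]methyl}-4-hydroxy-9-[(4aS,8aS)-2,5,5,8a-tetramethyl-3,4,4a,5,6,7,8,8a-octahydronaphthalen-1-yl]non-6-enoate | CC1=C(CC/C(=C/C[C@@H](O)[C@H](CC(=O)OC(C)(C)C)C(=O)N3[C@@H](Cc4ccccc4)COC3=O)CO[Si](C)(C)C(C)(C)C)[C@@]2(C)CCCC(C)(C)[C@@H]2CC1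
F4 | step 9 | tert-butyl (3S,4R,6Z)-3-{[(4S)-4-benzyl-2-oxo-1,3-oxazolidin-3-yl]carbonyl}-4-[(tert-butyldimethylsilyl)oxy]-7-{[(tert-butyldimethylsilyl)oxy]methyl}-9-[(4aS,8aS)-2,5,5,8a-tetramethyl-3,4,4a,5,6,7,8,8a-octahydronaphthalen-1-yl]non-6-enoate | CC1=C(CC/C(=C/C[C@@H](O[Si](C)(C)C(C)(C)C)[C@H](CC(=O)OC(C)(C)C)C(=O)N3[C@@H](Cc4ccccc4)COC3=O)CO[Si](C)(C)C(C)(C)C)[C@@]2(C)CCCC(C)(C)[C@@H]2CC1
F5 | step 9 | tert-butyl (3R,4R,6Z)-4-[(tert-butyldimethylsilyl)oxy]-7-{[(tert-butyldimethylsilyl)oxy]methyl}-3-(hydroxymethyl)-9-[(4aS,8aS)-2,5,5,8a-tetramethyl-3,4,4a,5,6,7,8,8a-octahydronaphthalen-1-yl]non-6-enoate | CC1=C(CC/C(=C/C[C@@H](O[Si](C)(C)C(C)(C)C)[C@H](CC(=O)OC(C)(C)C)CO)CO[Si](C)(C)C(C)(C)C)[C@@]2(C)CCCC(C)(C)[C@@H]2CC1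
F6 | step 9 | (4R)-4-[(1R,3Z)-1-[(tert-butyldimethylsilyl)oxy]-4-{[(tert-butyldimethylsilyl)oxy]methyl}-6-[(4aS,8aS)-2,5,5,8a-tetramethyl-3,4,4a,5,6,7,8,8a-octahydronaphthalen-1-yl]hex-3-en-1-yl]oxolan-2-one | CC1=C(CC/C(=C/C[C@@H](O[Si](C)(C)C(C)(C)C)[C@H]3COC(=O)C3)CO[Si](C)(C)C(C)(C)C)[C@@]2(C)CCCC(C)(C)[C@@H]2CC1
F7 | step 2 | 2-[(2Z,6E,10E)-3-{[(tert-butyldimethylsilyl)oxy]methyl}-7,11,15-trimethylhexadeca-2,6,10,14-tetraen-1-yl]-1,3-dioxolane | CC(C)=CCC/C(C)=C/CC/C(C)=C/CC/C(=C/CC1OCCO1)CO[Si](C)(C)C(C)(C)C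
F8 | step 1 | 1-[(tert-butyldimethylsilyl)oxy]propan-2-one N,N-dimethylhydrazone | CC(CO[Si](C)(C)C(C)(C)C)=NN(C)C
F9 | step 1 | (5E,9E)-1-[(tert-butyldimethylsilyl)oxy]-6,10,14-trimethylpentadeca-5,9,13-trien-2-one N,N-dimethylhydrazone | CC(C)=CCC/C(C)=C/CC/C(C)=C/CCC(CO[Si](C)(C)C(C)(C)C)=NN(C)C
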